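Two constants would tell you whether more free catalyst pays, one for the reaction and one for gas entering solution. Neither is given, so I reckon with times instead.

- green: left-handed substrate 1.2 M; right-handed substrate 1.2 M; gas 200 mM (held); free catalyst 0.5 mol%; run made earlier
- flask: left-handed substrate 1.8 M; gas 200 mM (held); free catalyst 0.5 mol%; right-handed substrate 1.8 M

- green (time / min: left-handed product / %): 0.250: 1.4; 0.833: 5.4; 1.33: 8.1; 2.00: 10.9; 3.00: 15.5

(scatter of a reading: 1 percentage point)

* factor on the rate of making left-handed product when 30 % of the left-handed substrate and right-handed substrate together are converted if free catalyst is charged twice over
* factor on the rate when 30 % of the left-handed substrate and right-handed substrate together are converted if free catalyst is charged at 2.5 mol% instead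

- free catalyst is single-handed; left-handed substrate and right-handed substrate are mirror images of each other, charged as a racemate, each of them at the stated concentration
- what was read earlier has a scatter of 1 percentage point, one standard deviation
- at the start none of the gas is in solution
- no earlier run changes the charge of free catalyst; that part of a forecast is a guess

Take the right-handed substrate as a spectator. At the last green reading the left-handed substrate then decays with 0.124 min⁻¹. The new flask has the same mol% on a higher substrate concentration, so its catalyst concentration is higher in the same proportion, and if the order in catalyst is one this gives 0.186 min⁻¹. At 30 % conversion the rate is then 0.134 M min⁻¹.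

Divide the saturation concentration by that rate and you get 1.50 min. This is the gas clock τ, the time saturated gas would last at that rate, with one gas per product.

I take τ as the sum of a reaction part, which shrinks with catalyst if the order is one (a guess), and a crossing time t, which stays. A lag of about the scatter over the slope, 0.194 min, would not stand out in the green readings, so I use that as my estimate of t.

The factors are then 1.77 and 3.30. At 2.5 mol% the reaction part, 0.261 min, stands beside t at 0.194 min, and these are of like size, so I call neither the rate-limiting step there, and the factor per unit of catalyst falls from 0.885 to 0.659. With little material, I would double the catalyst and leave the rest unchanged.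

The forecast gives 1.9 (1.4 to 2.1) and 4.4 (2.4 to 5.3), first order “trimmed slightly for possible gas-transfer limits”. Its second factor stands above mine.

The simulation gives 1.77 and 3.30.

    partner + free catalyst + left-handed substrate → free catalyst + left-handed product (k = 2.10 M⁻² s⁻¹)
    partner + free catalyst + right-handed substrate → free catalyst + right-handed product (k = 0.0975 M⁻² s⁻¹)
    free catalyst → spent catalyst (k = 5.61 × 10⁻⁶ s⁻¹)
    gas ⇌ partner, rate k4*(csat - [partner]) (kL = 0.117 s⁻¹)

Gas crossed into solution as the partner, which stood at 0.144 M after 0.300 min and 0.168 M after 3.00 min, and meanwhile the left-handed substrate fell to 59 % of its charge and the right-handed to 98 %. The gas clock, 1.50 min by my reckoning, reads 1.28 min at the flask's rate after 4.54 min, and the crossing time 0.142 min is 11.1 % of it; at 2.5 mol% the simulated factor shortens the clock to 0.389 min, of which crossing is 36.5 %.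

The data are calculated for an exercise.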